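The pitfall on this bench is to read the charge of second end groups as the yield of links, when links do not stay as they are made.

first end groups 0.39 M; second end groups 0.900 equiv; time 80 min
    first end groups + second end groups → links + released group (k1 = 7.8 M⁻¹ min⁻¹)
    first end groups + links ⇌ idle adduct, settled at all times (K2 = 3.1 M⁻¹)
    links ⇌ isomer of the product (K3 = 0.39, k3 = 0.72 min⁻¹)
- a species is counted by the first end groups in it: one idle adduct counts as two
- amounts and yields of links count idle adduct too
- in an amount of links, one idle adduct counts as one links
- the reaction counts as stopped when no species that holds the first end groups changes by six tenths of a point or more over the second half of the time
- run time (flask): 80 min
- which holds at 80 min: what has brought the reaction to rest, or that it has not come to rest (all of the first end groups has reacted / it is still moving / the second end groups has run out first / forward and back rates have come level)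
- amount of links at 80 min, in percent of the first end groups charged

For whoever takes over: second end groups are the limiting reagent here, so the first step can make at most 90.0 % of links, counted on first end groups. Near its end they meet excess first end groups in a pseudo-first-order fall, with our half-life 2.28 min, far shorter than the 80 min run; binding into idle adduct will lengthen it, but we expect them gone. The third step relaxes in 0.270 min, also short against the run. So we carry the kept fraction 71.9 %, the share of free links and isomer of the product together that stands as links at the balance of that step. This gives 64.7 % of links, and since links in idle adduct count yet stand outside that step, we expect this figure to lie below the flask's rather than above it. Leave the flask be: we expect waiting to add nothing.

The forecast says the second end groups has run out first and 66 %, above our figure, reasoning “the mixture comes to rest through their exhaustion”.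

This flask gives the second end groups has run out first and 65.9 %, which our product of ceiling and kept fraction undershot by 1.2 percentage points. In this flask the isomer of the product had reached 21.1 % by 4.00 min, and second end groups were still being used after that, standing at 2.75 % of their charge at 8.00 min; by 40.0 min they stood at 0.00824 %.

In the neighbour with 3.60 equiv of second end groups, first end groups are the smaller charge, so the ceiling is their whole charge and the kept fraction itself, 71.9 %, is our figure for links; that flask gives 71.9 %, with 0 % of its first end groups left.

(The rate constants were set for the occasion; no experiment stands behind them.)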